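Assumption: the (R,R)-bisphosphoramide/SiCl4 system is taken to add the dienolate to the Re face of prenal, which gives 13R. The configuration is confirmed on 18 by Mosher ester analysis, and the (S,S)-catalyst is used instead if the sign proves opposite.

## Retrosynthetic overview

1. Target 34 ⇐ global desilylation ⇐ C5 ketone 33 ⇐ oxidation of carbinol 32. The key C4–C5 bond comes from an α-selective barium-mediated carbonyl allylation of (2Z)-enal 30 (C5–C16) with allyl chloride 12 (arene + C1–C4).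
2. Enal 30 ⇐ (2Z)-enoate 28 ⇐ acetoacetate dianion alkylation of bromide 22, then (E)-enol triflate and iron-catalysed methylation (sets 6Z).
3. Bromide 22 ⇐ hydroxy ester 18 ⇐ catalytic enantioselective vinylogous Mukaiyama aldol of prenal (sets 13R and 10E).
4. Chloride 12 ⇐ E-selective SeO2 oxidation of a prenyl arene ⇐ aryllithium + prenyl bromide. The methyl ethers are exchanged for silyl ethers through the quinone so that the last step is a mild desilylation.
5. No ring is formed: the only ring (benzene) is bought with 4-methoxy-2-methylphenol.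

## Fragment A (arene + C1–C4)

Step 1
Reactants: 1 4-methoxy-2-methylphenol
Product: 2 2-bromo-4-methoxy-6-methylphenol
Conditions: NBS (1.0 equiv), i-Pr2NH (10 mol %), CH2Cl2, 0 °C
Reagents that add atoms: N-bromosuccinimide, O=C1CCC(=O)N1Br
Why: Electrophilic aromatic bromination goes to the only free position ortho to the free hydroxyl (para is blocked), and the amine-catalysed NBS protocol is ortho-selective for phenols.

Step 2
Reactants: 2 2-bromo-4-methoxy-6-methylphenol
Product: 3 1-bromo-2,5-dimethoxy-3-methylbenzene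
Conditions: MeI, K2CO3, acetone, reflux
Reagents that add atoms: iodomethane, CI
Why: Williamson ether synthesis of a phenol; the methyl ether is inert to the aryllithium chemistry that follows.

Step 3
Reactants: 3 1-bromo-2,5-dimethoxy-3-methylbenzene; 4 prenyl bromide (1-bromo-3-methylbut-2-ene)
Product: 6 1,4-dimethoxy-2-methyl-6-(3-methylbut-2-en-1-yl)benzene, via aryllithium 5 (not isolated)
Conditions: n-BuLi, THF, −78 °C; CuBr·SMe2 (10 mol %), 4, −78 °C → rt
Reagents that add atoms: none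
Why: Bromine–lithium exchange followed by copper-catalysed SN2 allylation with a primary allylic bromide gives the linear prenyl arene, because γ-attack would have to build a quaternary carbon.

Step 4
Reactants: 6 1,4-dimethoxy-2-methyl-6-(3-methylbut-2-en-1-yl)benzene
Product: 7 2-methyl-6-(3-methylbut-2-en-1-yl)-1,4-benzoquinone
Conditions: (NH4)2Ce(NO3)6 (2.5 equiv), MeCN/H2O 2:1, 0 °C, 20 min
Reagents that add atoms: water, O
Why: Oxidative demethylation of a 1,4-dimethoxyarene by tetravalent cerium gives the p-quinone and leaves the trisubstituted alkene alone; it is done here on a simple, robust substrate.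

Step 5
Reactants: 7 2-methyl-6-(3-methylbut-2-en-1-yl)-1,4-benzoquinone
Product: 8 2-methyl-6-(3-methylbut-2-en-1-yl)benzene-1,4-diol
Conditions: Na2S2O4, THF/H2O, rt, Ar
Reagents that add atoms: none
Why: Dithionite reduction of a quinone to the hydroquinone is instantaneous and neutral, so the ortho-prenyl phenol does not cyclise to a chroman.

Step 6
Reactants: 8 2-methyl-6-(3-methylbut-2-en-1-yl)benzene-1,4-diol
Product: 9 1,4-bis(tert-butyldimethylsilyloxy)-2-methyl-6-(3-methylbut-2-en-1-yl)benzene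
Conditions: TBSOTf (2.4 equiv), 2,6-lutidine, CH2Cl2, 0 °C
Reagents that add atoms: tert-butyldimethylsilyl triflate, CC(C)(C)[Si](C)(C)OS(=O)(=O)C(F)(F)F
Why: O-silylation with the silyl triflate also covers the hindered 2,6-disubstituted phenol, and lutidine keeps the medium non-acidic.

Step 7
Reactants: 9 1,4-bis(tert-butyldimethylsilyloxy)-2-methyl-6-(3-methylbut-2-en-1-yl)benzene
Product: 10 (2E)-4-[2,5-bis(tert-butyldimethylsilyloxy)-3-methylphenyl]-2-methylbut-2-en-1-ol
Conditions: SeO2 (0.3 equiv), t-BuOOH (3 equiv), salicylic acid (10 mol %), CH2Cl2, rt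
Reagents that add atoms: selenium dioxide (oxygen carrier), O=[Se]=O; tert-butyl hydroperoxide (terminal oxidant), CC(C)(C)OO
Why: SeO2 allylic oxidation (ene reaction then [2,3]-shift) attacks the E-methyl of the gem-dimethyl terminus, giving the (E)-allylic alcohol and leaving the benzylic CH2 untouched.

Step 8
Reactants: 10 (2E)-4-[2,5-bis(tert-butyldimethylsilyloxy)-3-methylphenyl]-2-methylbut-2-en-1-ol
Product: 12 1,4-bis(tert-butyldimethylsilyloxy)-2-[(2E)-4-chloro-3-methylbut-2-en-1-yl]-6-methylbenzene, via alkoxysulfonium chloride 11 (not isolated)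
Conditions: NCS, Me2S, CH2Cl2, −30 → 0 °C
Reagents that add atoms: N-chlorosuccinimide, O=C1CCC(=O)N1Cl
Why: Corey–Kim chlorination converts a primary allylic alcohol into the chloride by SN2 collapse of the alkoxysulfonium salt, without allylic transposition or E/Z change.

## Fragment B (C5–C16)

Step 9
Reactants: 13 ethyl 3-methylbut-2-enoate
Product: 15 tert-butyl[(1-ethoxy-3-methylbuta-1,3-dien-1-yl)oxy]dimethylsilane, via lithium dienolate 14 (not isolated)
Conditions: LiN(i-Pr)2, THF, −78 °C; TBSCl, DMPU, −78 °C → rt; distilled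
Reagents that add atoms: tert-butyldimethylsilyl chloride, CC(C)(C)[Si](C)(C)Cl
Why: γ-Deprotonation of the β,β-disubstituted enoate and O-silylation of the extended enolate give the silyl dienol ether (silyl ketene acetal formation).

Step 10
Reactants: 15 tert-butyl[(1-ethoxy-3-methylbuta-1,3-dien-1-yl)oxy]dimethylsilane; 16 3-methylbut-2-enal (prenal)
Product: 18 ethyl (2E,5R)-5-hydroxy-3,7-dimethylocta-2,6-dienoate, via trichlorosilyl ether 17 (not isolated)
Conditions: SiCl4 (1.1 equiv), (R,R)-bisphosphoramide [MeN(CH2)5NMe-bridged bis(N,N'-dimethyl-1,1'-binaphthyl-2,2'-diamine phosphoric triamide)] (2 mol %), CH2Cl2, −78 °C; sat. aq. NaHCO3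
Reagents that add atoms: none
Why: In this Lewis-base-activated SiCl4 vinylogous Mukaiyama aldol the chiral phosphoramide-bound silicon cation activates the enal and the dienolate attacks through its γ-carbon in an open transition state on the Re face; this sets 13R, and the s-trans dienolate gives the (E)-enoate.

Step 11
Reactants: 18 ethyl (2E,5R)-5-hydroxy-3,7-dimethylocta-2,6-dienoate
Product: 19 ethyl (2E,5R)-5-(tert-butyldimethylsilyloxy)-3,7-dimethylocta-2,6-dienoate
Conditions: TBSCl, imidazole, DMF, rt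
Reagents that add atoms: tert-butyldimethylsilyl chloride, CC(C)(C)[Si](C)(C)Cl
Why: Silylation of the secondary allylic alcohol under neutral conditions protects it for all later organometallic and oxidation steps without touching the stereocentre.

Step 12
Reactants: 19 ethyl (2E,5R)-5-(tert-butyldimethylsilyloxy)-3,7-dimethylocta-2,6-dienoate
Product: 20 (2E,5R)-5-(tert-butyldimethylsilyloxy)-3,7-dimethylocta-2,6-dien-1-ol
Conditions: i-Bu2AlH (2.2 equiv), CH2Cl2, −78 °C; aq. potassium sodium tartrate (KNaC4H4O6)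
Reagents that add atoms: none
Why: 1,2-Reduction of an α,β-unsaturated ester by the aluminium hydride gives the allylic alcohol with the alkene geometry unchanged.

Step 13
Reactants: 20 (2E,5R)-5-(tert-butyldimethylsilyloxy)-3,7-dimethylocta-2,6-dien-1-ol
Product: 22 (2E,5R)-1-bromo-5-(tert-butyldimethylsilyloxy)-3,7-dimethylocta-2,6-diene, via alkoxyphosphonium bromide 21 (not isolated)
Conditions: CBr4, PPh3, CH2Cl2, 0 °C; used crude
Reagents that add atoms: carbon tetrabromide, BrC(Br)(Br)Br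
Why: Appel bromination of a primary allylic alcohol proceeds by SN2 at carbon under neutral conditions, so neither the silyl ether nor the alkene geometry is affected.

Step 14
Reactants: 22 (2E,5R)-1-bromo-5-(tert-butyldimethylsilyloxy)-3,7-dimethylocta-2,6-diene; 23 methyl acetoacetate
Product: 25 methyl (6E,9R)-9-(tert-butyldimethylsilyloxy)-7,11-dimethyl-3-oxododeca-6,10-dienoate, via acetoacetate dianion 24 (not isolated)
Conditions: 23, NaH, THF, 0 °C; n-BuLi, 0 °C; 22, 0 °C; AcOH quench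
Reagents that add atoms: none
Why: Weiler dianion alkylation: the more reactive terminal (γ) carbanion of the acetoacetate dianion displaces the primary allylic bromide by SN2, forming C8–C9.

Step 15
Reactants: 25 methyl (6E,9R)-9-(tert-butyldimethylsilyloxy)-7,11-dimethyl-3-oxododeca-6,10-dienoate
Product: 27 methyl (2E,6E,9R)-9-(tert-butyldimethylsilyloxy)-7,11-dimethyl-3-(trifluoromethanesulfonyloxy)dodeca-2,6,10-trienoate, via ammonium enolate 26 (not isolated)
Conditions: Tf2O, aq. Me4NOH, toluene, 5 °C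
Reagents that add atoms: triflic anhydride, O=S(=O)(OS(=O)(=O)C(F)(F)F)C(F)(F)F
Why: Stereoselective enol triflation: with the non-chelating ammonium counter-ion the enolate adopts the dipole-minimised geometry and is triflated with the oxygen trans to the ester, giving the (E)-enol triflate.

Step 16
Reactants: 27 methyl (2E,6E,9R)-9-(tert-butyldimethylsilyloxy)-7,11-dimethyl-3-(trifluoromethanesulfonyloxy)dodeca-2,6,10-trienoate
Product: 28 methyl (2Z,6E,9R)-9-(tert-butyldimethylsilyloxy)-3,7,11-trimethyldodeca-2,6,10-trienoate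
Conditions: MeMgBr, Fe(acac)3 (5 mol %), THF/NMP, −30 °C
Reagents that add atoms: methylmagnesium bromide, C[Mg]Br
Why: Iron-catalysed cross-coupling of an alkenyl triflate with a Grignard reagent is faster than ester attack and goes with retention, so methyl takes the place trans to the ester and the chain ends up cis (2Z).

Step 17
Reactants: 28 methyl (2Z,6E,9R)-9-(tert-butyldimethylsilyloxy)-3,7,11-trimethyldodeca-2,6,10-trienoate
Product: 29 (2Z,6E,9R)-9-(tert-butyldimethylsilyloxy)-3,7,11-trimethyldodeca-2,6,10-trien-1-ol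
Conditions: i-Bu2AlH (2.2 equiv), CH2Cl2, −78 °C; aq. potassium sodium tartrate (KNaC4H4O6)
Reagents that add atoms: none
Why: 1,2-Reduction of the enoate by the aluminium hydride gives the neryl-type allylic alcohol with the Z geometry intact.

Step 18
Reactants: 29 (2Z,6E,9R)-9-(tert-butyldimethylsilyloxy)-3,7,11-trimethyldodeca-2,6,10-trien-1-ol
Product: 30 (2Z,6E,9R)-9-(tert-butyldimethylsilyloxy)-3,7,11-trimethyldodeca-2,6,10-trienal
Conditions: MnO2 (activated, excess), CH2Cl2, 0 °C → rt, dark; used at once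
Reagents that add atoms: none
Why: Heterogeneous MnO2 oxidation of an allylic alcohol is neutral and stops at the aldehyde, so the Z-enal is formed without isomerisation to the E-enal.

## Coupling and endgame

Step 19
Reactants: 12 1,4-bis(tert-butyldimethylsilyloxy)-2-[(2E)-4-chloro-3-methylbut-2-en-1-yl]-6-methylbenzene; 30 (2Z,6E,9R)-9-(tert-butyldimethylsilyloxy)-3,7,11-trimethyldodeca-2,6,10-trienal
Product: 32 (2E,6Z,10E,13R)-1-[2,5-bis(tert-butyldimethylsilyloxy)-3-methylphenyl]-13-(tert-butyldimethylsilyloxy)-3,7,11,15-tetramethylhexadeca-2,6,10,14-tetraen-5-ol (C5 epimer mixture), via allylbarium chloride 31 (not isolated)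
Conditions: BaI2, lithium biphenylide LiC12H10 (2 equiv), THF, rt; 12 (1.5 equiv), −78 °C, 30 min; 30, −78 °C; H2O
Reagents that add atoms: none
Why: Barium-mediated carbonyl allylation: allylbarium reagents made from zerovalent barium at −78 °C add 1,2 to aldehydes through their α-carbon with retention of the allyl E geometry, so the linear C4–C5 bond forms and the 2E and 6Z alkenes are kept. The C5 centre is not controlled and is removed in step 20.

Step 20
Reactants: 32 (2E,6Z,10E,13R)-1-[2,5-bis(tert-butyldimethylsilyloxy)-3-methylphenyl]-13-(tert-butyldimethylsilyloxy)-3,7,11,15-tetramethylhexadeca-2,6,10,14-tetraen-5-ol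
Product: 33 (2E,6Z,10E,13R)-1-[2,5-bis(tert-butyldimethylsilyloxy)-3-methylphenyl]-13-(tert-butyldimethylsilyloxy)-3,7,11,15-tetramethylhexadeca-2,6,10,14-tetraen-5-one
Conditions: Dess–Martin periodinane, NaHCO3, CH2Cl2, 0 °C
Reagents that add atoms: none
Why: Buffered Dess–Martin oxidation of the secondary allylic alcohol is fast and near-neutral, so the β,γ-alkene does not move into conjugation and the Z-enone does not isomerise.

Step 21
Reactants: 33 (2E,6Z,10E,13R)-1-[2,5-bis(tert-butyldimethylsilyloxy)-3-methylphenyl]-13-(tert-butyldimethylsilyloxy)-3,7,11,15-tetramethylhexadeca-2,6,10,14-tetraen-5-one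
Product: 34 (2E,6Z,10E,13R)-1-(2,5-dihydroxy-3-methylphenyl)-13-hydroxy-3,7,11,15-tetramethylhexadeca-2,6,10,14-tetraen-5-one
Conditions: Bu4NF/AcOH 1:1 (6 equiv), degassed THF, 0 °C → rt, Ar
Reagents that add atoms: none
Why: Acetic-acid-buffered fluoride desilylation removes the two aryl and the one allylic silyl ether in one operation without the base or acid that would isomerise the skipped dienone, ionise the allylic alcohol or oxidise the hydroquinone; C13 is untouched.

## Compound list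

1 | 4-methoxy-2-methylphenol | COc1ccc(O)c(C)c1 | starting material
2 | 2-bromo-4-methoxy-6-methylphenol | Cc1cc(OC)cc(Br)c1O | intermediate
3 | 1-bromo-2,5-dimethoxy-3-methylbenzene | Cc1cc(OC)cc(Br)c1OC | intermediate
4 | prenyl bromide (1-bromo-3-methylbut-2-ene) | CC(C)=CCBr | starting material
5 | (2,5-dimethoxy-3-methylphenyl)lithium | Cc1cc(OC)cc([Li])c1OC | intermediate (not isolated)
6 | 1,4-dimethoxy-2-methyl-6-(3-methylbut-2-en-1-yl)benzene | Cc1cc(OC)cc(CC=C(C)C)c1OC | intermediate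
7 | 2-methyl-6-(3-methylbut-2-en-1-yl)-1,4-benzoquinone | CC1=CC(=O)C=C(CC=C(C)C)C1=O | intermediate
8 | 2-methyl-6-(3-methylbut-2-en-1-yl)benzene-1,4-diol | Cc1cc(O)cc(CC=C(C)C)c1O | intermediate
9 | 1,4-bis(tert-butyldimethylsilyloxy)-2-methyl-6-(3-methylbut-2-en-1-yl)benzene | Cc1cc(O[Si](C)(C)C(C)(C)C)cc(CC=C(C)C)c1O[Si](C)(C)C(C)(C)C | intermediate
10 | (2E)-4-[2,5-bis(tert-butyldimethylsilyloxy)-3-methylphenyl]-2-methylbut-2-en-1-ol | Cc1cc(O[Si](C)(C)C(C)(C)C)cc(C/C=C(\C)CO)c1O[Si](C)(C)C(C)(C)C | intermediate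
11 | dimethyl(alkoxy)sulfonium chloride of 10 | Cc1cc(O[Si](C)(C)C(C)(C)C)cc(C/C=C(\C)CO[S+](C)C)c1O[Si](C)(C)C(C)(C)C.[Cl-] | intermediate (not isolated)
12 | 1,4-bis(tert-butyldimethylsilyloxy)-2-[(2E)-4-chloro-3-methylbut-2-en-1-yl]-6-methylbenzene | Cc1cc(O[Si](C)(C)C(C)(C)C)cc(C/C=C(\C)CCl)c1O[Si](C)(C)C(C)(C)C | intermediate
13 | ethyl 3-methylbut-2-enoate | CCOC(=O)C=C(C)C | starting material
14 | lithium 1-ethoxy-3-methylbuta-1,3-dien-1-olate | [Li]OC(OCC)=CC(C)=C | intermediate (not isolated)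
15 | tert-butyl[(1-ethoxy-3-methylbuta-1,3-dien-1-yl)oxy]dimethylsilane | CCOC(O[Si](C)(C)C(C)(C)C)=CC(C)=C | intermediate
16 | 3-methylbut-2-enal (prenal) | CC(C)=CC=O | starting material
17 | ethyl (2E,5R)-3,7-dimethyl-5-(trichlorosilyloxy)octa-2,6-dienoate | CCOC(=O)/C=C(\C)C[C@@H](O[Si](Cl)(Cl)Cl)C=C(C)C | intermediate (not isolated)
18 | ethyl (2E,5R)-5-hydroxy-3,7-dimethylocta-2,6-dienoate | CCOC(=O)/C=C(\C)C[C@@H](O)C=C(C)C | intermediate
19 | ethyl (2E,5R)-5-(tert-butyldimethylsilyloxy)-3,7-dimethylocta-2,6-dienoate | CCOC(=O)/C=C(\C)C[C@@H](O[Si](C)(C)C(C)(C)C)C=C(C)C | intermediate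
20 | (2E,5R)-5-(tert-butyldimethylsilyloxy)-3,7-dimethylocta-2,6-dien-1-ol | OC/C=C(\C)C[C@@H](O[Si](C)(C)C(C)(C)C)C=C(C)C | intermediate
21 | alkoxytriphenylphosphonium bromide of 20 | [Br-].c1ccc(cc1)[P+](OC/C=C(\C)C[C@@H](O[Si](C)(C)C(C)(C)C)C=C(C)C)(c1ccccc1)c1ccccc1 | intermediate (not isolated)
22 | (2E,5R)-1-bromo-5-(tert-butyldimethylsilyloxy)-3,7-dimethylocta-2,6-diene | BrC/C=C(\C)C[C@@H](O[Si](C)(C)C(C)(C)C)C=C(C)C | intermediate
23 | methyl acetoacetate | COC(=O)CC(C)=O | starting material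
24 | sodium lithium dianion of methyl acetoacetate | [Na+].[Li+].[CH2-]C(=O)[CH-]C(=O)OC | intermediate (not isolated)
25 | methyl (6E,9R)-9-(tert-butyldimethylsilyloxy)-7,11-dimethyl-3-oxododeca-6,10-dienoate | COC(=O)CC(=O)CC/C=C(\C)C[C@@H](O[Si](C)(C)C(C)(C)C)C=C(C)C | intermediate
26 | tetramethylammonium enolate of 25 | C[N+](C)(C)C.COC(=O)/C=C(/[O-])CC/C=C(\C)C[C@@H](O[Si](C)(C)C(C)(C)C)C=C(C)C | intermediate (not isolated)
27 | methyl (2E,6E,9R)-9-(tert-butyldimethylsilyloxy)-7,11-dimethyl-3-(trifluoromethanesulfonyloxy)dodeca-2,6,10-trienoate | COC(=O)/C=C(/OS(=O)(=O)C(F)(F)F)CC/C=C(\C)C[C@@H](O[Si](C)(C)C(C)(C)C)C=C(C)C | intermediate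
28 | methyl (2Z,6E,9R)-9-(tert-butyldimethylsilyloxy)-3,7,11-trimethyldodeca-2,6,10-trienoate | COC(=O)/C=C(/C)CC/C=C(\C)C[C@@H](O[Si](C)(C)C(C)(C)C)C=C(C)C | intermediate
29 | (2Z,6E,9R)-9-(tert-butyldimethylsilyloxy)-3,7,11-trimethyldodeca-2,6,10-trien-1-ol | OC/C=C(/C)CC/C=C(\C)C[C@@H](O[Si](C)(C)C(C)(C)C)C=C(C)C | intermediate
30 | (2Z,6E,9R)-9-(tert-butyldimethylsilyloxy)-3,7,11-trimethyldodeca-2,6,10-trienal | O=C/C=C(/C)CC/C=C(\C)C[C@@H](O[Si](C)(C)C(C)(C)C)C=C(C)C | intermediate
31 | allylbarium chloride from 12 | Cc1cc(O[Si](C)(C)C(C)(C)C)cc(C/C=C(\C)C[Ba]Cl)c1O[Si](C)(C)C(C)(C)C | intermediate (not isolated)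
32 | (2E,6Z,10E,13R)-1-[2,5-bis(tert-butyldimethylsilyloxy)-3-methylphenyl]-13-(tert-butyldimethylsilyloxy)-3,7,11,15-tetramethylhexadeca-2,6,10,14-tetraen-5-ol (C5 epimers) | Cc1cc(O[Si](C)(C)C(C)(C)C)cc(C/C=C(\C)CC(O)/C=C(/C)CC/C=C(\C)C[C@@H](O[Si](C)(C)C(C)(C)C)C=C(C)C)c1O[Si](C)(C)C(C)(C)C | intermediate
33 | (2E,6Z,10E,13R)-1-[2,5-bis(tert-butyldimethylsilyloxy)-3-methylphenyl]-13-(tert-butyldimethylsilyloxy)-3,7,11,15-tetramethylhexadeca-2,6,10,14-tetraen-5-one | Cc1cc(O[Si](C)(C)C(C)(C)C)cc(C/C=C(\C)CC(=O)/C=C(/C)CC/C=C(\C)C[C@@H](O[Si](C)(C)C(C)(C)C)C=C(C)C)c1O[Si](C)(C)C(C)(C)C | intermediate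
34 | (2E,6Z,10E,13R)-1-(2,5-dihydroxy-3-methylphenyl)-13-hydroxy-3,7,11,15-tetramethylhexadeca-2,6,10,14-tetraen-5-one | Cc1cc(O)cc(C/C=C(\C)CC(=O)/C=C(/C)CC/C=C(\C)C[C@@H](O)C=C(C)C)c1O | target

## Summary

Total step count: 21.
Longest linear sequence: 13 steps (13 → 34, steps 9–21); the arene branch is 11 steps (steps 1–8 and 19–21).

The three steps most likely to fail:

**Step 10 (enantioselective vinylogous aldol on prenal; ee, E-selectivity and catalyst sense).** The fallback sets out from 16 and comes back at 19. Prenal 16 is added to doubly deprotonated (R)-2-hydroxy-1,2,2-triphenylethyl acetate (LiN(i-Pr)2, THF, −78 then −100 °C), an auxiliary-controlled acetate aldol known to give (R)-carbinols. This gives (1R)-2-hydroxy-1,2,2-triphenylethyl (3R)-3-hydroxy-5-methylhex-4-enoate F1, which is recrystallised to one diastereomer. K2CO3/MeOH transesterification gives methyl (3R)-3-hydroxy-5-methylhex-4-enoate F2, and the auxiliary diol is recovered. A crossed Claisen condensation with excess lithio ethyl acetate (THF, −78 → −40 °C; the alkoxide of F2 guards against β-elimination) gives ethyl (5R)-5-hydroxy-7-methyl-3-oxooct-6-enoate F3. TBSCl/imidazole gives ethyl (5R)-5-(tert-butyldimethylsilyloxy)-7-methyl-3-oxooct-6-enoate F4. Tf2O with aq. LiOH (chelated enolate) gives ethyl (2Z,5R)-5-(tert-butyldimethylsilyloxy)-7-methyl-3-(trifluoromethanesulfonyloxy)octa-2,6-dienoate F5. MeMgBr/Fe(acac)3 coupling with retention then gives the (2E)-enoate 19.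

**Step 15 (E-selective enol triflation, which decides the 6Z geometry).** The fallback sets out from 22 and comes back at 28. Bromide 22 is alkylated with lithiated 1-(trimethylsilyl)propyne (n-BuLi, THF, −78 °C) to give (5E,8R)-8-(tert-butyldimethylsilyloxy)-6,10-dimethyl-1-(trimethylsilyl)undeca-5,9-dien-1-yne F6. K2CO3/MeOH removes the alkynyl silyl group to give (5E,8R)-8-(tert-butyldimethylsilyloxy)-6,10-dimethylundeca-5,9-dien-1-yne F7. n-BuLi gives the lithium acetylide of F7, F8 (not isolated), and methyl chloroformate traps it as methyl (6E,9R)-9-(tert-butyldimethylsilyloxy)-7,11-dimethyldodeca-6,10-dien-2-ynoate F9. Me2CuLi (THF, −78 °C, MeOH quench at −78 °C) adds methyl and copper syn across the triple bond, so the chain ends up cis to the ester, which is 28.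

**Step 19 (allylbarium coupling; α/γ ratio, Wurtz coupling, handling of activated barium).** The fallback sets out from 12 (with 30) and comes back at 33. Chloride 12 is converted with PhSO2Na (DMF, rt) into 1,4-bis(tert-butyldimethylsilyloxy)-2-methyl-6-[(2E)-3-methyl-4-(phenylsulfonyl)but-2-en-1-yl]benzene F10. n-BuLi (THF, −78 °C) gives the α-lithio sulfone F11 (not isolated), which adds through its sulfonyl-bearing carbon to enal 30 in an aldol-type addition to give the β-hydroxy sulfone F12 as an isomer mixture. Dess–Martin oxidation gives the β-keto sulfone F13. SmI2 (THF/MeOH, −78 °C) cleaves the C–S bond, and kinetic α-protonation of the resulting dienolate gives the β,γ-unsaturated ketone 33.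

## Further compounds

F1 | step 10 | (1R)-2-hydroxy-1,2,2-triphenylethyl (3R)-3-hydroxy-5-methylhex-4-enoate | CC(C)=C[C@H](O)CC(=O)O[C@H](c1ccccc1)C(O)(c1ccccc1)c1ccccc1
F2 | step 10 | methyl (3R)-3-hydroxy-5-methylhex-4-enoate | COC(=O)C[C@@H](O)C=C(C)C
F3 | step 10 | ethyl (5R)-5-hydroxy-7-methyl-3-oxooct-6-enoate | CCOC(=O)CC(=O)C[C@@H](O)C=C(C)C
F4 | step 10 | ethyl (5R)-5-(tert-butyldimethylsilyloxy)-7-methyl-3-oxooct-6-enoate | CCOC(=O)CC(=O)C[C@@H](O[Si](C)(C)C(C)(C)C)C=C(C)C
F5 | step 10 | ethyl (2Z,5R)-5-(tert-butyldimethylsilyloxy)-7-methyl-3-(trifluoromethanesulfonyloxy)octa-2,6-dienoate | CCOC(=O)/C=C(\OS(=O)(=O)C(F)(F)F)C[C@@H](O[Si](C)(C)C(C)(C)C)C=C(C)C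
F6 | step 15 | (5E,8R)-8-(tert-butyldimethylsilyloxy)-6,10-dimethyl-1-(trimethylsilyl)undeca-5,9-dien-1-yne | C[Si](C)(C)C#CCC/C=C(\C)C[C@@H](O[Si](C)(C)C(C)(C)C)C=C(C)C
F7 | step 15 | (5E,8R)-8-(tert-butyldimethylsilyloxy)-6,10-dimethylundeca-5,9-dien-1-yne | C#CCC/C=C(\C)C[C@@H](O[Si](C)(C)C(C)(C)C)C=C(C)C
F8 | step 15 | lithium acetylide of F7 | [Li]C#CCC/C=C(\C)C[C@@H](O[Si](C)(C)C(C)(C)C)C=C(C)C
F9 | step 15 | methyl (6E,9R)-9-(tert-butyldimethylsilyloxy)-7,11-dimethyldodeca-6,10-dien-2-ynoate | COC(=O)C#CCC/C=C(\C)C[C@@H](O[Si](C)(C)C(C)(C)C)C=C(C)C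
F10 | step 19 | 1,4-bis(tert-butyldimethylsilyloxy)-2-methyl-6-[(2E)-3-methyl-4-(phenylsulfonyl)but-2-en-1-yl]benzene | Cc1cc(O[Si](C)(C)C(C)(C)C)cc(C/C=C(\C)CS(=O)(=O)c2ccccc2)c1O[Si](C)(C)C(C)(C)C
F11 | step 19 | α-lithio derivative of sulfone F10 | Cc1cc(O[Si](C)(C)C(C)(C)C)cc(C/C=C(\C)C([Li])S(=O)(=O)c2ccccc2)c1O[Si](C)(C)C(C)(C)C
F12 | step 19 | (2E,6Z,10E,13R)-1-[2,5-bis(tert-butyldimethylsilyloxy)-3-methylphenyl]-13-(tert-butyldimethylsilyloxy)-3,7,11,15-tetramethyl-4-(phenylsulfonyl)hexadeca-2,6,10,14-tetraen-5-ol (isomer mixture at C4 and C5) | Cc1cc(O[Si](C)(C)C(C)(C)C)cc(C/C=C(\C)C(C(O)/C=C(/C)CC/C=C(\C)C[C@@H](O[Si](C)(C)C(C)(C)C)C=C(C)C)S(=O)(=O)c2ccccc2)c1O[Si](C)(C)C(C)(C)C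
F13 | step 19 | (2E,6Z,10E,13R)-1-[2,5-bis(tert-butyldimethylsilyloxy)-3-methylphenyl]-13-(tert-butyldimethylsilyloxy)-3,7,11,15-tetramethyl-4-(phenylsulfonyl)hexadeca-2,6,10,14-tetraen-5-one (C4 epimers) | Cc1cc(O[Si](C)(C)C(C)(C)C)cc(C/C=C(\C)C(C(=O)/C=C(/C)CC/C=C(\C)C[C@@H](O[Si](C)(C)C(C)(C)C)C=C(C)C)S(=O)(=O)c2ccccc2)c1O[Si](C)(C)C(C)(C)C
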